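Target 28 ⇐ 8-O-methacryloylation and 9-O-acetylation of furanone diol 25 ⇐ acid cascade of epoxide 23 (transannular opening at C8, then closure of the furanone ring O–C3=C2–C1(=O)–C10) ⇐ oxidative lactonisation (C6–O–C12) and outer-face epoxidation of the (E)-C8=C9 olefin of 19.
Key disconnection C1–C10: ten-membered vinylogous ester 19 ⇐ potassium alkoxide of cyclohexenol 16, by an anionic oxy-Cope ring expansion that forms C1–C10 while the temporary C3–C8 bond (absent from the target) is cut.
Enabling feature: in the ten-membered carbocycle C1–C10 lies across from C3 and C8. C3 is the enol-ether carbon of the furanone (ketone oxidation level), so C1≡C2–C3(O−)–C8–C9=C10 is a 3-oxido-1,5-enyne. Joining C3 to C8 contracts the carbocycle to a six-membered ring (C3–C8) that already holds the cis C4=C5 olefin with C15, the oxygen at C6 and the C11–C13 unit at C7, i.e. a γ-oxygenated carvone.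
Ring A ⇐ (R)-carvone 1: C12 allylic oxidation, α'-hydroxylation (C6), 1,3-enone transposition (epoxidation, Wharton, MnO2), C8 allylation, Wacker oxidation, (Z)-enol silylation, ethoxyethynyl addition.
Ring order: six-membered ring A (chiral pool) → ten-membered carbocycle (step 11) → γ-lactone (step 13) → furanone (step 15).

Key step: step 11

Remark: locants C1–C15 follow the germacrane numbering of the target and are used for every intermediate (C1 furanone carbonyl carbon, C3 furanone enol-ether carbon, C10 quaternary carbon bearing O and CH3, C12 lactone carbonyl carbon); the target is taken as (4Z,6R,7S,8S,9S,10S); TBS = tert-butyldimethylsilyl, TIPS = triisopropylsilyl; the C3 configuration of 16 and the C1=C2 geometry of 19 are drawn for the expected isomers and are without consequence.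

Step 1
Reactants: 1 (R)-carvone
Product: 2 (R)-10-hydroxycarvone (C12 alcohol)
Conditions: SeO2 (cat.), t-BuOOH, CH2Cl2, rt
Reagents that add atoms: tert-butyl hydroperoxide, CC(C)(C)OO (the oxygen atom, relayed by SeO2)
Why: Allylic oxidation (SeO2 ene reaction, then [2,3] shift) should attack the electron-rich 1,1-disubstituted olefin at its methyl group (C12) and leave the deactivated enone olefin alone; no stereocentre is touched.

Step 2
Reactants: 2 (R)-10-hydroxycarvone
Product: 4 6,12-diol (6-OH trans to the C7 side chain), via dilithium dianion 3 (not isolated)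
Conditions: LiN(i-Pr)2 (2.2 equiv), THF, −78 °C; 3-phenyl-2-(phenylsulfonyl)oxaziridine; aq. NH4Cl
Reagents that add atoms: 3-phenyl-2-(phenylsulfonyl)oxaziridine, O=S(=O)(c1ccccc1)N1OC1c1ccccc1
Why: Enolate hydroxylation with an N-sulfonyloxaziridine: the kinetic α'-enolate (C6) should take up oxygen anti to the neighbouring C7 side chain, which sets the C6–O bond trans to it as the trans-fused lactone requires.

Step 3
Reactants: 4 6,12-diol
Product: 5 6,12-bis-TBS ether
Conditions: TBSCl, imidazole, DMF, rt
Reagents that add atoms: tert-butyldimethylsilyl chloride, CC(C)(C)[Si](C)(C)Cl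
Why: Imidazole-promoted silyl ether formation masks both hydroxyls for the basic and oxidative steps that follow and affects no stereocentre.

Step 4
Reactants: 5 6,12-bis-TBS ether
Product: 6 3,4-epoxy-5-ketone
Conditions: H2O2 (30%), NaOH (cat.), MeOH, 0 °C
Reagents that add atoms: hydrogen peroxide, OO
Why: Weitz–Scheffer nucleophilic epoxidation acts only on the enone olefin; the epoxide configuration (drawn anti to the C7 side chain) does not matter, because C4 becomes trigonal in step 5 and C3 in step 6.

Step 5
Reactants: 6 3,4-epoxy-5-ketone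
Product: 8 transposed allylic alcohol (3-OH with C4=C5 olefin), via epoxy hydrazone 7 (not isolated)
Conditions: N2H4·H2O, AcOH (cat.), MeOH, 0 °C to rt
Reagents that add atoms: none
Why: Wharton transposition: the epoxy hydrazone fragments with loss of N2, moving the oxygen from C5 to C3 and the olefin to C4=C5, so that the C6 silyloxy group ends up γ to the future ketone without being touched.

Step 6
Reactants: 8 transposed allylic alcohol
Product: 9 ring A enone (3-ketone with cis C4=C5 and 6-OTBS)
Conditions: MnO2, CH2Cl2, rt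
Reagents that add atoms: none
Why: MnO2 oxidation is selective for the allylic alcohol and should give the transposed enone while the silyl ethers and the isolated olefin stay inert.

Step 7
Reactants: 9 ring A enone; 10 allyl bromide
Product: 12 8-allyl enone (6,7-trans and 7,8-trans), via lithium enolate 11 (not isolated)
Conditions: LiN(i-Pr)2, THF, −78 °C; 10, DMPU, −78 to −20 °C
Reagents that add atoms: allyl bromide 10, C=CCBr
Why: Kinetic α'-deprotonation at C8 and alkylation of the lithium enolate anti to the neighbouring C7 side chain (1,2-induction) should give the all-equatorial product and so set C8.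

Step 8
Reactants: 12 8-allyl enone
Product: 13 8-acetonyl enone (1,4-diketone)
Conditions: PdCl2 (cat.), CuCl (cat.), O2, DMF/H2O, rt
Reagents that add atoms: water, O (oxygen of the new carbonyl; O2 is the terminal oxidant)
Why: Tsuji–Wacker oxidation converts the monosubstituted terminal olefin into the methyl ketone (C10) and should leave the 1,1-disubstituted and trisubstituted olefins alone.

Step 9
Reactants: 13 8-acetonyl enone
Product: 14 (Z)-TIPS enol ether ketone (C9=C10 with O cis to C8)
Conditions: i-Pr3SiOTf, Et3N, CH2Cl2, 0 °C to rt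
Reagents that add atoms: triisopropylsilyl trifluoromethanesulfonate, CC(C)[Si](OS(=O)(=O)C(F)(F)F)(C(C)C)C(C)C
Why: Soft enolisation under equilibrating conditions should give the more substituted (Z)-silyl enol ether of the side-chain ketone, while the ring ketone, whose only α'-hydrogen is tertiary and hindered, stays as it is; the bulky silyl group is chosen because it should not migrate to the alkoxide of step 11.

Step 10
Reactants: 14 (Z)-TIPS enol ether ketone; 15 ethoxyacetylene
Product: 16 ethoxyethynyl carbinol (tertiary alcohol at C3)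
Conditions: 15, n-BuLi, THF, −78 °C; then 14; H2O
Reagents that add atoms: ethoxyacetylene 15, C#COCC
Why: 1,2-Addition of the lithium alkynide to the ketone (axial attack should favour the epimer drawn); the C3 configuration is irrelevant because C3 becomes trigonal in step 11.

Step 11
Reactants: 16 ethoxyethynyl carbinol
Product: 19 ten-membered vinylogous ester (1-ethoxy-1,4,8-trien-3-one with 10-OTIPS), via potassium alkoxide 17 (not isolated), via potassium allenolate 18 (not isolated)
Conditions: KH, 18-crown-6, THF, −20 °C to rt; AcOH, −78 °C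
Reagents that add atoms: none
Why: Proposed new method: deprotonation gives the potassium 3-oxido-1,5-enyne 17, whose alkoxide weakens the C3–C8 ring bond so that a charge-accelerated [3,3]-sigmatropic shift cuts C3–C8 and joins the alkynyl ether carbon C1 to the enol ether carbon C10, the allenolate 18 then being protonated at C2 to the vinylogous ester 19; the closest known reaction type is the anionic oxy-Cope four-carbon ring expansion of 1-alkynyl-2-alkenylcyclohexanols, extended here to an alkoxyalkyne and a silyl enol ether so that the new bond joins two oxygen-bearing carbons. The ten-membered carbocycle is closed by ring expansion through a six-centre cyclic transition state (ring A opens as C1–C10 forms), so no end-to-end macrocyclisation is needed. The new quaternary stereocentre C10 is set by suprafacial chirality transfer from C8: the side chain should react in the rotamer with C9=C10 eclipsing C8–H (the other rotamer suffers A(1,3) strain between the silyloxy group and C7), which gives the (E)-C8=C9 olefin and, with the (Z)-enol ether, the (10S) configuration. Both C3 epimers of 16 converge on the same product, and the cis C4=C5 olefin is carried over unchanged from ring A. The step needs the [3,3] shift to outrun loss of the alkynide (retro-addition) and O-to-O silyl transfer; the low temperature, the electron-rich termini and the bulky triisopropylsilyl group on the enol oxygen are there to secure this.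

Step 12
Reactants: 19 ten-membered vinylogous ester
Product: 20 6,12-diol (10-OTIPS kept)
Conditions: HF·pyridine, pyridine/THF, 0 °C
Reagents that add atoms: none
Why: Fluoride-mediated desilylation should cleave the primary and secondary TBS ethers, while the hindered tertiary TIPS ether and the vinylogous ester survive the buffered medium.

Step 13
Reactants: 20 6,12-diol
Product: 22 6,12-lactone (α-methylene-γ-butyrolactone), via hydroxy enal 21 (not isolated)
Conditions: TEMPO (cat.), PhI(OAc)2, CH2Cl2, rt
Reagents that add atoms: none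
Why: Oxoammonium (TEMPO) oxidation takes the primary allylic alcohol to hydroxy enal 21, whose lactol is oxidised on to the lactone (oxidative lactonisation); the trans ring fusion follows from C7 of carvone and C6 of step 2.

Step 14
Reactants: 22 6,12-lactone
Product: 23 8,9-epoxide
Conditions: m-CPBA, NaHCO3, CH2Cl2, 0 °C
Reagents that add atoms: 3-chloroperoxybenzoic acid, O=C(OO)c1cccc(Cl)c1
Why: Prilezhaev epoxidation of the only electron-rich olefin left, the strained (E)-C8=C9 bond, should occur from its exposed outer face (the inner face is covered by the C1–C3 segment of the ring), which sets C9 and places the epoxide oxygen anti to the C3 carbonyl across the ring.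

Step 15
Reactants: 23 8,9-epoxide
Product: 25 furanone 8,9-diol, via anti-diol 24 (not isolated)
Conditions: aq. HF (48%), MeCN, 0 °C to rt
Reagents that add atoms: water, O
Why: Acid cascade: the C3 carbonyl oxygen, held over the back of C8 by the ring, should open the protonated epoxide with inversion at C8, and hydrolysis of the resulting oxocarbenium ion gives anti-diol 24 with C9 retained; loss of the silyl group then lets O10 add to C3 and ethanol leave from C1 (cyclodehydration of the α'-hydroxy vinylogous ester), closing the 3(2H)-furanone.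

Step 16
Reactants: 25 furanone 8,9-diol; 26 methacrylic anhydride
Product: 27 8-methacrylate (9-OH free)
Conditions: 26, Et3N, DMAP (cat.), CH2Cl2, −20 °C
Reagents that add atoms: methacrylic anhydride 26, C=C(C)C(=O)OC(=O)C(C)=C
Why: DMAP-catalysed acylation should take place at the less hindered C8 hydroxyl, the C9 hydroxyl being shielded by the adjacent quaternary C10.

Step 17
Reactants: 27 8-methacrylate
Product: 28 CNP0365569.2 (target)
Conditions: Ac2O, pyridine, DMAP, CH2Cl2, rt
Reagents that add atoms: acetic anhydride, CC(=O)OC(C)=O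
Why: DMAP-catalysed acetylation of the remaining hindered secondary alcohol completes the target without touching any stereocentre.

Compound list
1 | (R)-carvone | CC1=CC[C@H](CC1=O)C(C)=C | starting material
2 | (R)-10-hydroxycarvone (C12 alcohol) | CC1=CC[C@H](CC1=O)C(=C)CO | intermediate
3 | dilithium dianion of 2 (C6 enolate, C12 alkoxide) | CC1=CC[C@@H](C(=C)C[O-])C=C1[O-].[Li+].[Li+] | intermediate
4 | 6,12-diol, 6-OH trans to the C7 side chain | CC1=CC[C@H]([C@H](O)C1=O)C(=C)CO | intermediate
5 | 6,12-bis-TBS ether of 4 | CC1=CC[C@H]([C@H](O[Si](C)(C)C(C)(C)C)C1=O)C(=C)CO[Si](C)(C)C(C)(C)C | intermediate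
6 | 3,4-epoxy-5-ketone (epoxide anti to the C7 side chain) | C[C@@]12O[C@@H]1C[C@H]([C@H](O[Si](C)(C)C(C)(C)C)C2=O)C(=C)CO[Si](C)(C)C(C)(C)C | intermediate
7 | epoxy hydrazone of 6 | C[C@@]12O[C@@H]1C[C@H]([C@H](O[Si](C)(C)C(C)(C)C)C2=NN)C(=C)CO[Si](C)(C)C(C)(C)C | intermediate
8 | transposed allylic alcohol (3-OH, C4=C5, 6-OTBS) | CC1=C[C@@H](O[Si](C)(C)C(C)(C)C)[C@H](C(=C)CO[Si](C)(C)C(C)(C)C)C[C@H]1O | intermediate
9 | ring A enone (3-ketone, cis C4=C5, 6-OTBS trans to C7 side chain) | CC1=C[C@@H](O[Si](C)(C)C(C)(C)C)[C@H](C(=C)CO[Si](C)(C)C(C)(C)C)CC1=O | intermediate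
10 | allyl bromide | C=CCBr | starting material
11 | lithium enolate of 9 (C3–C8) | CC1=C[C@@H](O[Si](C)(C)C(C)(C)C)[C@H](C(=C)CO[Si](C)(C)C(C)(C)C)C=C1[O-].[Li+] | intermediate
12 | 8-allyl enone, substituents at C6, C7, C8 all trans | CC1=C[C@@H](O[Si](C)(C)C(C)(C)C)[C@H](C(=C)CO[Si](C)(C)C(C)(C)C)[C@@H](CC=C)C1=O | intermediate
13 | 8-acetonyl enone (1,4-diketone) | CC1=C[C@@H](O[Si](C)(C)C(C)(C)C)[C@H](C(=C)CO[Si](C)(C)C(C)(C)C)[C@@H](CC(C)=O)C1=O | intermediate
14 | (Z)-TIPS enol ether ketone (C9=C10, O cis to C8) | CC1=C[C@@H](O[Si](C)(C)C(C)(C)C)[C@H](C(=C)CO[Si](C)(C)C(C)(C)C)[C@@H](/C=C(/C)O[Si](C(C)C)(C(C)C)C(C)C)C1=O | intermediate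
15 | ethoxyacetylene | C#COCC | starting material
16 | ethoxyethynyl carbinol (C3 tertiary alcohol, alkynyl cis to the C8 side chain) | CC1=C[C@@H](O[Si](C)(C)C(C)(C)C)[C@H](C(=C)CO[Si](C)(C)C(C)(C)C)[C@@H](/C=C(/C)O[Si](C(C)C)(C(C)C)C(C)C)[C@@]1(O)C#COCC | intermediate
17 | potassium alkoxide of 16 | CC1=C[C@@H](O[Si](C)(C)C(C)(C)C)[C@H](C(=C)CO[Si](C)(C)C(C)(C)C)[C@@H](/C=C(/C)O[Si](C(C)C)(C(C)C)C(C)C)[C@@]1([O-])C#COCC.[K+] | intermediate
18 | potassium allenolate (ten-membered ring, C1=C2=C3–O−) | CCOC1=C=C([O-])/C(C)=C\[C@@H](O[Si](C)(C)C(C)(C)C)[C@H](C(=C)CO[Si](C)(C)C(C)(C)C)/C=C/[C@]1(C)O[Si](C(C)C)(C(C)C)C(C)C.[K+] | intermediate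
19 | ten-membered vinylogous ester (1-ethoxy-3-oxo, 4Z, 8E, 6-OTBS, 12-OTBS, 10-OTIPS, 10S) | CCO/C1=C/C(=O)/C(C)=C\[C@@H](O[Si](C)(C)C(C)(C)C)[C@H](C(=C)CO[Si](C)(C)C(C)(C)C)/C=C/[C@]1(C)O[Si](C(C)C)(C(C)C)C(C)C | intermediate
20 | 6,12-diol of 19 | CCO/C1=C/C(=O)/C(C)=C\[C@@H](O)[C@H](C(=C)CO)/C=C/[C@]1(C)O[Si](C(C)C)(C(C)C)C(C)C | intermediate
21 | hydroxy enal (C12 aldehyde, 6-OH) | CCO/C1=C/C(=O)/C(C)=C\[C@@H](O)[C@H](C(=C)C=O)/C=C/[C@]1(C)O[Si](C(C)C)(C(C)C)C(C)C | intermediate
22 | 6,12-lactone (trans-fused α-methylene-γ-butyrolactone, 8E olefin) | CCO/C1=C/C(=O)/C(C)=C\[C@H]2OC(=O)C(=C)[C@@H]2/C=C/[C@]1(C)O[Si](C(C)C)(C(C)C)C(C)C | intermediate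
23 | 8,9-epoxide (trans, on the outer face) | CCO/C1=C/C(=O)/C(C)=C\[C@H]2OC(=O)C(=C)[C@@H]2[C@H]3O[C@@H]3[C@]1(C)O[Si](C(C)C)(C(C)C)C(C)C | intermediate
24 | 8,9-anti-diol vinylogous ester | CCO/C1=C/C(=O)/C(C)=C\[C@H]2OC(=O)C(=C)[C@@H]2[C@H](O)[C@H](O)[C@]1(C)O[Si](C(C)C)(C(C)C)C(C)C | intermediate
25 | furanone 8,9-diol (3,10-oxygen-bridged 3(2H)-furanone, 6,12-lactone) | O[C@H]1[C@H]2C(=C)C(=O)O[C@@H]2/C=C(/C)C2=CC(=O)[C@@](C)(O2)[C@H]1O | intermediate
26 | methacrylic anhydride | C=C(C)C(=O)OC(=O)C(C)=C | starting material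
27 | 8-methacrylate, 9-OH free | C=C(C)C(=O)O[C@H]1[C@H]2C(=C)C(=O)O[C@@H]2/C=C(/C)C2=CC(=O)[C@@](C)(O2)[C@H]1O | intermediate
28 | CNP0365569.2, (4Z,6R,7S,8S,9S,10S)-9-acetoxy-8-methacryloyloxy furanoheliangolide | C=C(C)C(=O)O[C@H]1[C@H]2C(=C)C(=O)O[C@@H]2/C=C(/C)C2=CC(=O)[C@@](C)(O2)[C@H]1OC(C)=O | target

Total step count: 17. Longest linear sequence: 17 steps (1 to 28); the added fragments 10, 15 and 26 are commercial.

Steps most likely to fail

Step 11 (Proposed new method). The alkoxide may fragment back to ketone 14 and alkynide, or be quenched by silyl or proton transfer, instead of undergoing the [3,3] shift; a less selective side-chain rotamer would also erode the C10 configuration. The fallback uses known chemistry and sets out from 14. Addition of (Z)-2-ethoxyvinyllithium (from (Z)-1-bromo-2-ethoxyethene and n-BuLi) should give the 1,2-dialkenyl carbinol F1. Its potassium alkoxide (KH, 18-crown-6, THF) undergoes the classical all-alkene anionic oxy-Cope six-to-ten ring expansion, and cold protonation gives the β-ethoxy ketone F2 (C1 epimers; C10 is controlled by the same C8 centre and (Z)-enol ether). Dehydrogenation of C1–C2 with IBX removes the C1 stereocentre and comes back to the route at 19.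

Step 9. Enolisation may go toward the methyl group or involve the ring ketone, C8 may epimerise, or the 1,4-diketone may close to a furan (Paal–Knorr type) under the silyl triflate. The fallback sets out from 12 and hides the ring ketone for the duration. Luche reduction (NaBH4, CeCl3) gives allylic alcohol F3 and acetylation gives acetate F4. Tsuji–Wacker oxidation gives acetoxy ketone F5, and silylation (i-Pr3SiOTf, Et3N, long equilibration) of what is then the only ketone gives acetoxy silyl enol ether F6. Methanolysis (K2CO3, MeOH) gives hydroxy silyl enol ether F7, and MnO2 oxidation comes back to the route at 14.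

Step 15 (with the facial selectivity of step 14 feeding into it). The nucleophilic C2 of the vinylogous ester may form a transannular C–C bond to C8, or the epoxide may open at C9, instead of oxygen participation at C8. The fallback sets out from 22 and avoids the epoxide. Aqueous HF alone closes the furanone to the (E)-olefinic furanone lactone F8. Thiyl-radical isomerisation (PhSSPh, hν) gives the less strained (Z)-olefinic furanone lactone F9. Dihydroxylation with OsO4 (cat.) and N-methylmorpholine N-oxide from the convex face then comes back to the route at 25, since syn addition to the Z-olefin gives the same anti relationship as anti addition to the E-olefin.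

Further compounds
F1 | step 11 | (Z)-2-ethoxyvinyl carbinol (1,2-dialkenyl cyclohexenol) | CC1=C[C@@H](O[Si](C)(C)C(C)(C)C)[C@H](C(=C)CO[Si](C)(C)C(C)(C)C)[C@@H](/C=C(/C)O[Si](C(C)C)(C(C)C)C(C)C)[C@@]1(O)/C=C\OCC
F2 | step 11 | ten-membered β-ethoxy ketone (1-ethoxy-3-oxo, 4Z, 8E, C1 epimers) | CCOC1CC(=O)/C(C)=C\[C@@H](O[Si](C)(C)C(C)(C)C)[C@H](C(=C)CO[Si](C)(C)C(C)(C)C)/C=C/[C@]1(C)O[Si](C(C)C)(C(C)C)C(C)C
F3 | step 9 | 8-allyl allylic alcohol (3-OH) | CC1=C[C@@H](O[Si](C)(C)C(C)(C)C)[C@H](C(=C)CO[Si](C)(C)C(C)(C)C)[C@@H](CC=C)[C@@H]1O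
F4 | step 9 | 8-allyl allylic acetate | CC1=C[C@@H](O[Si](C)(C)C(C)(C)C)[C@H](C(=C)CO[Si](C)(C)C(C)(C)C)[C@@H](CC=C)[C@@H]1OC(C)=O
F5 | step 9 | 8-acetonyl allylic acetate | CC1=C[C@@H](O[Si](C)(C)C(C)(C)C)[C@H](C(=C)CO[Si](C)(C)C(C)(C)C)[C@@H](CC(C)=O)[C@@H]1OC(C)=O
F6 | step 9 | (Z)-TIPS enol ether allylic acetate | CC1=C[C@@H](O[Si](C)(C)C(C)(C)C)[C@H](C(=C)CO[Si](C)(C)C(C)(C)C)[C@@H](/C=C(/C)O[Si](C(C)C)(C(C)C)C(C)C)[C@@H]1OC(C)=O
F7 | step 9 | (Z)-TIPS enol ether allylic alcohol | CC1=C[C@@H](O[Si](C)(C)C(C)(C)C)[C@H](C(=C)CO[Si](C)(C)C(C)(C)C)[C@@H](/C=C(/C)O[Si](C(C)C)(C(C)C)C(C)C)[C@@H]1O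
F8 | step 15 | (E)-8,9-olefinic furanone lactone | C=C1C(=O)O[C@@H]2/C=C(/C)C3=CC(=O)[C@@](C)(O3)/C=C/[C@@H]12
F9 | step 15 | (Z)-8,9-olefinic furanone lactone | C=C1C(=O)O[C@@H]2/C=C(/C)C3=CC(=O)[C@@](C)(O3)/C=C\[C@@H]12
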